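**Plan**

1. Numbering follows the target: O1, C2 (heptyl), C3, C4 (ketone), C4a, C5, C6 (decyl), O7, C8 (lactone carbonyl), C8a. Ring A is the lactone and ring B the dihydropyranone.
2. Retrosynthesis cuts the enol ether bond O1–C8a (ring B) and the lactone bond O7–C8 (ring A) in one operation. It then cuts C4a–C8a (C-acylation by an oxalyl unit), a temporary O7–C4 enol ether bond (alkyne hydroalkoxylation), and the propargylic bonds C3–C4 and C4a–C5 to acetylene and two epoxides.
3. Enabling feature: C8a is both the β-carbon of the ring B enone (C4=O, C4a=C8a) and the α-carbon of the ring A lactone (C8=O). C4–C4a–C8a–C8 is therefore a masked 2,4-dioxo ester, with O1 placed for six-membered closure on C8a and O7 for six-membered closure on C8.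
4. Forward: acetylene is alkylated by one epoxide on each side. O7 is parked on C4 as a 4,5-dihydrofuran, which makes C4a the only nucleophilic carbon for acylation by methyl chlorooxoacetate. Acid then closes ring B (O1–C8a) with opening of the temporary ring, and ring A (O7–C8), in the same operation.
5. Stereochemistry: C2 (S) comes from (S)-2-heptyloxirane and C6 (R) from (R)-2-decyloxirane; no C–O bond at either stereocentre is broken at any stage.

Key step: step 5

Remark: both epoxides are taken as purchased single enantiomers (each is otherwise available in one operation by hydrolytic kinetic resolution of the inexpensive racemate).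

**Step 1**
Reactants: 1 (S)-2-heptyloxirane; 2 lithium acetylide–ethylenediamine complex
Product: 3 (4S)-undec-1-yn-4-ol
Conditions: LiC≡CH·H2NCH2CH2NH2 (1.5 equiv), DMSO, 0 to 23 °C; then H2O
Reagents that add atoms: lithium acetylide–ethylenediamine complex, [Li+].[C-]#C.NCCN
Why: SN2 opening of the terminal epoxide at its unsubstituted carbon by the acetylide (epoxide alkynylation) leaves the C–O bond of the stereocentre untouched, so the (S) carbinol that becomes C2 is carried over from 1.

**Step 2**
Reactants: 3 (4S)-undec-1-yn-4-ol; 4 tert-butyldimethylsilyl chloride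
Product: 5 tert-butyldimethyl{[(4S)-undec-1-yn-4-yl]oxy}silane
Conditions: TBSCl, imidazole, DMF, 23 °C
Reagents that add atoms: tert-butyldimethylsilyl chloride, CC(C)(C)[Si](C)(C)Cl
Why: Imidazole-promoted silylation of a secondary alcohol masks O1, so that later only O7 can add to the alkyne, and the silyl ether should tolerate n-BuLi and BF3·OEt2 at low temperature.

**Step 3**
Reactants: 5 tert-butyldimethyl{[(4S)-undec-1-yn-4-yl]oxy}silane; 6 (R)-2-decyloxirane
Product: 8 (11R,16S)-16-[(tert-butyldimethylsilyl)oxy]tricos-13-yn-11-ol, via lithium acetylide 7 (not isolated)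
Conditions: n-BuLi, THF, −78 °C; BF3·OEt2, then 6, −78 °C; then H2O
Reagents that add atoms: (R)-2-decyloxirane, CCCCCCCCCC[C@@H]1CO1
Why: Yamaguchi–Hirao alkynylation, in which the lithium acetylide activated by BF3·OEt2 opens the terminal epoxide at the primary carbon, so the (R) carbinol that becomes C6 is carried over from 6 with its C–O bond intact.

**Step 4**
Reactants: 8 (11R,16S)-16-[(tert-butyldimethylsilyl)oxy]tricos-13-yn-11-ol; 9 methyl chlorooxoacetate
Product: 11 methyl 2-[(5R)-2-{(2S)-2-[(tert-butyldimethylsilyl)oxy]nonyl}-5-decyl-4,5-dihydrofuran-3-yl]-2-oxoacetate, via silyloxy dihydrofuran 10 (not isolated)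
Conditions: Ph3PAuNTf2 (2 mol %), CH2Cl2, 23 °C; then pyridine, ClCOCO2Me, 0 °C
Reagents that add atoms: methyl chlorooxoacetate, COC(=O)C(=O)Cl
Why: 5-endo-dig hydroalkoxylation of the homopropargylic alcohol by a cationic monovalent gold catalyst should give the 4,5-dihydrofuran, whose only nucleophilic carbon (C4a) is then C-acylated by the chlorooxoacetate (acylation of an enol ether by an activated acid chloride, pyridine taking up HCl), which fixes the regiochemistry of the C4a–C8a bond.

**Step 5**
Reactants: 11 methyl 2-[(5R)-2-{(2S)-2-[(tert-butyldimethylsilyl)oxy]nonyl}-5-decyl-4,5-dihydrofuran-3-yl]-2-oxoacetate; 12 water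
Product: 15 (2S,6R)-6-decyl-2-heptyl-2,3,5,6-tetrahydro-4H,8H-pyrano[3,4-b]pyran-4,8-dione, via hydroxy dihydrofuran keto ester 13 (not isolated), via hydroxy pyranone ester 14 (not isolated)
Conditions: TsOH·H2O (0.5 equiv), MeCN–H2O 20:1, 45 °C; then same flask, PhMe, 80 °C, 5 Å molecular sieves (removal of MeOH)
Reagents that add atoms: water, O
Why: Proposed new method: acid should first remove the silyl group; the freed C2 hydroxyl (O1) then adds 6-exo-trig to the C8a ketone, the hemiketal loses water to the cation O1–C8a=C4a–C4=O7(+) stabilised by both oxygens, and water re-adds at C4 so that the temporary dihydrofuran opens to the C4 ketone and ring B stands as the vinylogous ester, after which the released O7 hydroxyl, held cis to the ester by the C4a=C8a bond, lactonises 6-exo-trig onto C8 to close ring A with loss of methanol. The closest known reaction types are the acid-catalysed cyclodehydration of δ-hydroxy-β-diketones to 2,3-dihydro-4H-pyran-4-ones, the acid-catalysed alkoxy exchange of β-alkoxy enones and the acyl-lactone rearrangement that interconverts acyl lactones and dihydrofuran esters, which have not been run as one ring-switching cascade on a 3-oxalyl-4,5-dihydrofuran. No stereocentre is formed and neither C2–O1 nor C6–O7 is broken, so both configurations are carried through. The step needs site selectivity of two hydroxyls among three electrophilic carbons (C4, C8a, C8): O1 can reach only C8a in a six-membered mode (C4 would need a four-membered and C8 a seven-membered ring), while O7 can return reversibly to C4 or C8a as five-membered enol ethers but leaves the equilibrium only by acylation at C8, which is possible once O1 occupies C8a and is made irreversible by removal of methanol.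

**Compound list**

1 | (S)-2-heptyloxirane | CCCCCCC[C@H]1CO1 | starting material
2 | lithium acetylide–ethylenediamine complex | [Li+].[C-]#C.NCCN | starting material
3 | (4S)-undec-1-yn-4-ol | CCCCCCC[C@H](O)CC#C | intermediate
4 | tert-butyldimethylsilyl chloride | CC(C)(C)[Si](C)(C)Cl | starting material
5 | tert-butyldimethyl{[(4S)-undec-1-yn-4-yl]oxy}silane | CCCCCCC[C@H](O[Si](C)(C)C(C)(C)C)CC#C | intermediate
6 | (R)-2-decyloxirane | CCCCCCCCCC[C@@H]1CO1 | starting material
7 | {(4S)-4-[(tert-butyldimethylsilyl)oxy]undec-1-yn-1-yl}lithium | CCCCCCC[C@H](O[Si](C)(C)C(C)(C)C)CC#C[Li] | intermediate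
8 | (11R,16S)-16-[(tert-butyldimethylsilyl)oxy]tricos-13-yn-11-ol | CCCCCCC[C@H](O[Si](C)(C)C(C)(C)C)CC#CC[C@H](O)CCCCCCCCCC | intermediate
9 | methyl chlorooxoacetate | COC(=O)C(=O)Cl | starting material
10 | tert-butyl({(2S)-1-[(5R)-5-decyl-4,5-dihydrofuran-2-yl]nonan-2-yl}oxy)dimethylsilane | CCCCCCC[C@H](O[Si](C)(C)C(C)(C)C)CC1=CC[C@@H](CCCCCCCCCC)O1 | intermediate
11 | methyl 2-[(5R)-2-{(2S)-2-[(tert-butyldimethylsilyl)oxy]nonyl}-5-decyl-4,5-dihydrofuran-3-yl]-2-oxoacetate | CCCCCCC[C@H](O[Si](C)(C)C(C)(C)C)CC1=C(C(=O)C(=O)OC)C[C@@H](CCCCCCCCCC)O1 | intermediate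
12 | water | O | starting material
13 | methyl 2-{(5R)-5-decyl-2-[(2S)-2-hydroxynonyl]-4,5-dihydrofuran-3-yl}-2-oxoacetate | CCCCCCC[C@H](O)CC1=C(C(=O)C(=O)OC)C[C@@H](CCCCCCCCCC)O1 | intermediate
14 | methyl (2S)-2-heptyl-5-[(2R)-2-hydroxydodecyl]-4-oxo-3,4-dihydro-2H-pyran-6-carboxylate | CCCCCCC[C@H]1CC(=O)C(C[C@H](O)CCCCCCCCCC)=C(C(=O)OC)O1 | intermediate
15 | (2S,6R)-6-decyl-2-heptyl-2,3,5,6-tetrahydro-4H,8H-pyrano[3,4-b]pyran-4,8-dione | CCCCCCCCCC[C@@H]1CC2=C(O[C@@H](CCCCCCC)CC2=O)C(=O)O1 | target

**Summary**

Total step count: 5. Longest linear sequence: 5 steps (1 → 3 → 5 → 8 → 11 → 15).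

**Steps most likely to fail**

Step 5. The five-membered enol ether may re-close (O7 back onto C4, or onto C8a) faster than O7 is acylated, so that the material rests as dihydrofuran isomers, or the β-hydroxy ketone may lose water before ring B closes. The fallback makes the lactone first, so that O7 is committed before O1 is set free; it sets out from 8 and comes back at 15. Hydroxyl-directed hydration of the alkyne (Ph3PAuNTf2 cat., 1,4-dioxane–H2O, 23 °C; 5-endo-dig addition, then hydrolysis of the enol ether) should give the γ-hydroxy ketone (11R,16S)-16-[(tert-butyldimethylsilyl)oxy]-11-hydroxytricosan-14-one F1. Acylation of its hydroxyl with 9 and pyridine in CH2Cl2 at 0 °C gives the mixed oxalate methyl (11R,16S)-16-[(tert-butyldimethylsilyl)oxy]-14-oxotricosan-11-yl oxalate F2. Treatment with LiN(SiMe3)2 in THF at −78 °C should effect a Dieckmann (intramolecular Claisen) closure, in which only the C4a enolate reaches the distal ester carbonyl through a six-membered transition state, to the enolised keto lactone (6R)-4-{(3S)-3-[(tert-butyldimethylsilyl)oxy]decanoyl}-6-decyl-3-hydroxy-5,6-dihydro-2H-pyran-2-one F3. TsOH·H2O in wet MeCN and then warm PhMe removes the silyl group and closes ring B by the classical cyclodehydration of a δ-hydroxy-β-dicarbonyl compound, giving 15.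

Step 4. The cationic gold catalyst may add unreacted 8 across the newly formed enol ether, or move the double bond to the exocyclic position, so that acylation is lost or goes to the wrong carbon. The fallback makes C4a nucleophilic as a vinyllithium instead of an enol ether carbon; it sets out from 8 and comes back at 11. Iodocyclisation (I2, NaHCO3, MeCN, 0 °C; 5-endo-dig) should give tert-butyl({(2S)-1-[(5R)-5-decyl-3-iodo-4,5-dihydrofuran-2-yl]nonan-2-yl}oxy)dimethylsilane F4. Iodine–lithium exchange (t-BuLi, Et2O, −78 °C) and addition of the vinyllithium to excess dimethyl oxalate then gives 11.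

Step 3. BF3·OEt2 may rearrange or oligomerise the epoxide, or loosen the silyl ether, before the alkynyl nucleophile opens the ring. The fallback changes the electrophile to a cyclic sulfate that needs no Lewis acid; it sets out from 5 and comes back at 8. Purchased (R)-dodecane-1,2-diol F5 is converted with SOCl2 into the cyclic sulfite (4R)-4-decyl-1,3,2-dioxathiolane 2-oxide F6, which is oxidised (RuCl3 cat., NaIO4, MeCN–H2O) to the cyclic sulfate (4R)-4-decyl-1,3,2-dioxathiolane 2,2-dioxide F7. The lithium acetylide 7, made from 5 with n-BuLi, opens F7 at the primary carbon to lithium (11R,16S)-16-[(tert-butyldimethylsilyl)oxy]tricos-13-yn-11-yl sulfate F8. Mild hydrolysis of the sulfate monoester (cat. H2SO4, 1 equiv H2O, THF, 23 °C) gives 8.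

**Further compounds**

F1 | step 5 | (11R,16S)-16-[(tert-butyldimethylsilyl)oxy]-11-hydroxytricosan-14-one | CCCCCCC[C@H](O[Si](C)(C)C(C)(C)C)CC(=O)CC[C@H](O)CCCCCCCCCC
F2 | step 5 | methyl (11R,16S)-16-[(tert-butyldimethylsilyl)oxy]-14-oxotricosan-11-yl oxalate | CCCCCCC[C@H](O[Si](C)(C)C(C)(C)C)CC(=O)CC[C@H](OC(=O)C(=O)OC)CCCCCCCCCC
F3 | step 5 | (6R)-4-{(3S)-3-[(tert-butyldimethylsilyl)oxy]decanoyl}-6-decyl-3-hydroxy-5,6-dihydro-2H-pyran-2-one | CCCCCCC[C@H](O[Si](C)(C)C(C)(C)C)CC(=O)C1=C(O)C(=O)O[C@H](CCCCCCCCCC)C1
F4 | step 4 | tert-butyl({(2S)-1-[(5R)-5-decyl-3-iodo-4,5-dihydrofuran-2-yl]nonan-2-yl}oxy)dimethylsilane | CCCCCCC[C@H](O[Si](C)(C)C(C)(C)C)CC1=C(I)C[C@@H](CCCCCCCCCC)O1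
F5 | step 3 | (R)-dodecane-1,2-diol | CCCCCCCCCC[C@@H](O)CO
F6 | step 3 | (4R)-4-decyl-1,3,2-dioxathiolane 2-oxide | CCCCCCCCCC[C@@H]1COS(=O)O1
F7 | step 3 | (4R)-4-decyl-1,3,2-dioxathiolane 2,2-dioxide | CCCCCCCCCC[C@@H]1COS(=O)(=O)O1
F8 | step 3 | lithium (11R,16S)-16-[(tert-butyldimethylsilyl)oxy]tricos-13-yn-11-yl sulfate | CCCCCCC[C@H](O[Si](C)(C)C(C)(C)C)CC#CC[C@H](OS(=O)(=O)[O-])CCCCCCCCCC.[Li+]
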